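The rate constants are made up; the rest is arithmetic.

I began with the easy step, the exchange of substrate with its dormant form.

    substrate + reagent → first product (k1 = 1.77 /M/min)
    reagent + first product → bis adduct (k2 = 1.04 /M/min)
    substrate ⇌ dormant form (K3 = 0.73, k3 = 0.419 /min)
    substrate + first product → side product (k4 = 0.250 /M/min)

| setting | south-west | west | east |
|---|---|---|---|
| substrate | 0.20 M | 0.20 M | 0.20 M |
| reagent | 0.100 M | 0.200 M | 0.400 M |
| time | 20 min | 20 min | 20 min |

1. amount of first product at the end, in percent of the substrate charged for south-west, west, east, in this order
2. how the row runs (rises all the way / falls all the way / rises, then falls / falls, then rises / hardly changes)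

In the south-west flask that exchange relaxed with a half-life of 0.698 min, shorter than the 3.9 min of substrate by step 1, so I froze the ratio of dormant form to substrate at 0.73. Reagent then met 57.8% of the pool of substrate and dormant form, so step 1 worked on that pool with a constant of 1.02 /M/min, against 1.04 /M/min for step 2. I called step 2's constant over this one the effective selectivity factor, 1.02.

At a factor of one, and leaving aside step 4, which is slower than step 1 in the south-west flask, I reckoned first product as a fraction of the charge as −x ln x, where x is the fraction of the pool left. That crests at 36.8%. Counting one reagent per first product and two per bis adduct, the crest costs a reagent charge of 0.179 M. So the south-west charge stood below it, while the west charge and the east charge stood above it. The east pool's half-life at its charge, 1.69 min, was shorter than the run. So I committed to a row that rises, then falls, below the crest of that reckoning, and to no further figures.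

The forecast gave 23%, 29% and 12%, so rises, then falls, holding that “the middle charge ends highest”.

The simulation gave 23.1%, 29.5% and 13.4%: rises, then falls.

The row turned at 0.19 M, beside my 0.179 M. In the south-west flask first product was made 3.31 times faster than it was used up at 2.26 min, each step taken net, but by 20.0 min made over used stood at 0.349. With the factor at 1.02, the west flask's remaining pool of 27.4% gives 35.5%, and its first product plus half its side product stood at 36.4%. The east flask's pool of 5.48% gives 15.9%, and the same sum there stood at 16.4%.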